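**Plan**
1. Retrosynthesis: the ester C–O bonds at C9 (trienoic acid 53) and C8 (protected 2-(hydroxymethyl)acrylic acid 59) are cut first; the lactone carbonyl C12 is taken back to a cyclic acetal and C10–C14 to an enol triflate plus CO.
2. The ten-membered ring holds a 1,5-diene (C1=C10 and C4=C5 on either side of C2–C3) and C10 carries the one-carbon group C14, so cutting C2–C3 and restoring C5–C10 ([3,3] retron) leads to the cis-1-vinyl-2-isopropenylcyclohexan-1-ol 28.
3. Forward: butenolide 1 (C5–C9) takes C11–C13 by cuprate addition and O6 by enolate hydroxylation; lactol methylenation, chelate-controlled addition of the C10/C1 alkenyl unit and ring-closing metathesis give the cyclohexene; epoxidation, isopropenyl opening and methylenation give 28.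
4. Ring order: tetrahydrofuran acetal O6–C12 (step 8), cyclohexene (step 14), ten-membered ring by six-to-ten expansion (step 20), lactone by oxidation (step 23); acid 53 is built from neryl acetate by two Z-selective phosphonate olefinations.
5. Stereochemistry: C8 from 1; C7 and C6 by anti additions on the lactone; C9 by Cram-chelate addition; the temporary C5/C10 centres by Sharpless epoxidation and SN2 opening, which together with the trans-fused acetal ring fix the chair of the [3,3] shift and so both ring alkene geometries; side-chain alkenes from neryl acetate and Still–Gennari olefination.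

Key step: step 20

Notation: germacrane numbering (C1–C15; C12 lactone carbonyl, C14 formyl carbon) for the core, C1′–C12′ for the side-chain acid; TBDPS = tert-butyldiphenylsilyl, TBS = tert-butyldimethylsilyl, PMB = 4-methoxybenzyl, MOP = 2-methoxypropan-2-yl.
Assumption: lactol 9, acetals 13–15, 20–24, 26–32 and lactol 33 are carried as epimer mixtures at the (hemi)acetal carbon, left undefined in their SMILES; this centre is erased in steps 6 and 23.

**Route**

Step 1
Reactants: 1 (S)-5-(hydroxymethyl)furan-2(5H)-one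
Product: 2 (S)-5-[(tert-butyldiphenylsilyloxy)methyl]furan-2(5H)-one
Conditions: t-BuPh2SiCl, imidazole, DMF, 0 °C to rt
Reagents that add atoms: tert-butyl(chloro)diphenylsilane, CC(C)(C)[Si](Cl)(c1ccccc1)c1ccccc1
Why: Imidazole-promoted silylation of the primary alcohol installs the bulky group that shields one face of the butenolide.

Step 2
Reactants: 2 (S)-5-[(tert-butyldiphenylsilyloxy)methyl]furan-2(5H)-one; 3 2-bromo-3,3-diethoxyprop-1-ene
Product: 6 (4R,5S)-5-[(tert-butyldiphenylsilyloxy)methyl]-4-(3,3-diethoxyprop-1-en-2-yl)dihydrofuran-2(3H)-one, via (3,3-diethoxyprop-1-en-2-yl)lithium 4 (not isolated), via lithium bis(3,3-diethoxyprop-1-en-2-yl)cuprate 5 (not isolated)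
Conditions: 3, t-BuLi (2 equiv), Et2O, −78 °C; copper iodide (CuI, 0.5 equiv), −40 °C; then 2, −78 °C; NH4Cl aq.
Reagents that add atoms: none
Why: Halogen–lithium exchange and transmetalation give a Gilman cuprate whose conjugate addition to the butenolide occurs anti to the C8 silyloxymethyl group, setting C7 trans to C8 and bringing in C11–C13 as a masked 2-formylvinyl unit.

Step 3
Reactants: 6 (4R,5S)-5-[(tert-butyldiphenylsilyloxy)methyl]-4-(3,3-diethoxyprop-1-en-2-yl)dihydrofuran-2(3H)-one
Product: 7 (3S,4S,5S)-5-[(tert-butyldiphenylsilyloxy)methyl]-4-(3,3-diethoxyprop-1-en-2-yl)-3-hydroxydihydrofuran-2(3H)-one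
Conditions: KN(SiMe3)2, THF, −78 °C; 2-(phenylsulfonyl)-3-phenyloxaziridine, −78 °C; NH4Cl aq.
Reagents that add atoms: 2-(phenylsulfonyl)-3-phenyloxaziridine, O=S(=O)(N1OC1c1ccccc1)c1ccccc1
Why: Enolate oxidation with the sulfonyloxaziridine (Davis oxidation) delivers oxygen to the enolate face opposite the adjacent C7 substituent, setting C6 trans to C7.

Step 4
Reactants: 7 (3S,4S,5S)-hydroxy lactone
Product: 8 O6-MOP ether of lactone 7
Conditions: 2-methoxypropene, pyridinium p-toluenesulfonate (cat.), CH2Cl2, 0 °C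
Reagents that add atoms: 2-methoxypropene, COC(C)=C
Why: Acid-catalysed addition of the alcohol to the enol ether (mixed ketal formation) gives a base-stable O6 protecting group that cannot migrate and is removed by the mild acid of step 8.

Step 5
Reactants: 8 O6-MOP lactone
Product: 9 lactol of 8 (tetrahydrofuran-2-ol; both anomers)
Conditions: i-Bu2AlH, CH2Cl2, −78 °C
Reagents that add atoms: none
Why: i-Bu2AlH reduction of a γ-lactone at −78 °C stops at the aluminium hemiacetal and should give the lactol on work-up.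

Step 6
Reactants: 9 lactol
Product: 10 (2S,3R,4R)-1-[(tert-butyldiphenylsilyl)oxy]-3-(3,3-diethoxyprop-1-en-2-yl)-4-[(2-methoxypropan-2-yl)oxy]hex-5-en-2-ol (chain C9–C8–C7–C6–C5=CH2; free C8–OH)
Conditions: Ph3PCH3Br, KN(SiMe3)2, THF, 0 °C; then 9, 0 °C to rt
Reagents that add atoms: methyltriphenylphosphonium bromide, C[P+](c1ccccc1)(c1ccccc1)c1ccccc1.[Br-]
Why: Wittig methylenation of the ring-opened hydroxy-aldehyde tautomer installs the C5 vinyl group for metathesis and frees O8 without touching C6.

Step 7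
Reactants: 10 hex-5-en-2-ol
Product: 11 C8 PMB ether of 10
Conditions: NaH, 4-methoxybenzyl chloride, Bu4NI (cat.), THF/DMF, 0 °C to rt
Reagents that add atoms: 4-methoxybenzyl chloride, COc1ccc(CCl)cc1
Why: Williamson etherification; the PMB ether is chosen because it chelates magnesium in step 12 and is removed oxidatively in step 38.

Step 8
Reactants: 11 C8 PMB ether
Product: 13 cyclic ethyl acetal (2-ethoxy-3-methylenetetrahydrofuran closing O6 onto C12; C6 vinyl and C7 chain trans), via C6 alcohol 12 (not isolated)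
Conditions: pyridinium p-toluenesulfonate (cat.), EtOH, 0 °C to rt
Reagents that add atoms: none
Why: Acetal exchange: ethanolysis removes the mixed ketal and the freed C6 hydroxyl displaces one ethoxy group of the neighbouring acetal (5-exo transacetalisation), giving a 2-alkoxytetrahydrofuran that protects O6 and C12 together and later locks the carbocycle conformation.

Step 9
Reactants: 13 cyclic ethyl acetal
Product: 14 primary C9 alcohol
Conditions: Bu4NF, THF, 0 °C to rt
Reagents that add atoms: none
Why: Fluoride-mediated desilylation of the primary silyl ether; the acetal and the PMB ether are inert to fluoride.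

Step 10
Reactants: 14 primary C9 alcohol
Product: 15 C9 aldehyde (α-OPMB)
Conditions: Dess–Martin periodinane, pyridine, CH2Cl2, 0 °C
Reagents that add atoms: none
Why: Dess–Martin oxidation should give the α-alkoxy aldehyde under buffered conditions that do not epimerise C8.

Step 11
Reactants: 16 2-bromoprop-2-en-1-ol
Product: 17 [(2-bromoprop-2-en-1-yl)oxy](tert-butyl)dimethylsilane
Conditions: t-BuMe2SiCl, imidazole, CH2Cl2, 0 °C to rt
Reagents that add atoms: tert-butyl(chloro)dimethylsilane, CC(C)(C)[Si](C)(C)Cl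
Why: Standard silylation gives a bromoalkene fit for halogen–lithium exchange.

Step 12
Reactants: 15 C9 aldehyde; 17 [(2-bromoprop-2-en-1-yl)oxy](tert-butyl)dimethylsilane
Product: 20 C9 allylic alcohol (8,9-syn; C10 bearing =CH2 and CH2OTBS), via {3-[(tert-butyldimethylsilyl)oxy]prop-1-en-2-yl}lithium 18 (not isolated), via {3-[(tert-butyldimethylsilyl)oxy]prop-1-en-2-yl}magnesium bromide 19 (not isolated)
Conditions: 17, t-BuLi (2 equiv), Et2O, −78 °C; MgBr2·OEt2; then 15 premixed with MgBr2·OEt2, CH2Cl2, −78 °C; NH4Cl aq.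
Reagents that add atoms: none
Why: Chelation-controlled carbonyl addition (Cram chelate model): magnesium bridges the aldehyde oxygen and the α-OPMB oxygen, so the alkenyl Grignard reagent attacks the face opposite the C7 branch and sets C9 syn to C8 (threo 8,9-diol pattern).

Step 13
Reactants: 20 C9 allylic alcohol
Product: 21 C9 TBS ether of 20 (metathesis substrate)
Conditions: t-BuMe2SiOTf, 2,6-lutidine, CH2Cl2, −78 °C
Reagents that add atoms: tert-butyldimethylsilyl trifluoromethanesulfonate, CC(C)(C)[Si](C)(C)OS(=O)(=O)C(F)(F)F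
Why: Silyl triflate silylation of the hindered secondary allylic alcohol is fast at −78 °C, where the acetal is not activated.

Step 14
Reactants: 21 bis-TBS diene
Product: 22 cyclohexene (C5=C10; C10–CH2OTBS; C9–OTBS; C8–OPMB; tetrahydrofuran acetal trans-fused at C6/C7)
Conditions: second-generation Hoveyda–Grubbs catalyst (5 mol%), toluene, 80 °C
Reagents that add atoms: none
Why: Ring-closing olefin metathesis: the catalyst loads on the monosubstituted C5 alkene and closes onto the 1,1-disubstituted C10 alkene to give the trisubstituted six-membered ring (the C11 methylene could only close a four-membered ring), with loss of ethene.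

Step 15
Reactants: 22 cyclohexene
Product: 23 C1 primary allylic alcohol
Conditions: HF·pyridine, pyridine, THF, 0 °C
Reagents that add atoms: none
Why: Selective desilylation: the unhindered primary allylic silyl ether is cleaved by buffered HF·pyridine much faster than the hindered secondary C9 ether.

Step 16
Reactants: 23 C1 allylic alcohol
Product: 24 5,10-epoxy alcohol (epoxide oxygen trans to O6 and O9)
Conditions: Ti(OiPr)4, diethyl D-(−)-tartrate, t-BuOOH, 4 Å molecular sieves, CH2Cl2, −20 °C
Reagents that add atoms: tert-butyl hydroperoxide, CC(C)(C)OO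
Why: Sharpless asymmetric epoxidation of the primary allylic alcohol; the D-tartrate ligand delivers oxygen to the ring face opposite the C6 and C9 oxygens (reagent control), setting C10 and C5.

Step 17
Reactants: 24 5,10-epoxy alcohol; 25 prop-1-en-2-ylmagnesium bromide
Product: 26 C1,C10-diol (C5 isopropenyl trans to O10)
Conditions: 25 (4 equiv), copper iodide (CuI, 15 mol%), THF, −30 to 0 °C; NH4Cl aq.
Reagents that add atoms: none
Why: Copper-catalysed Grignard opening of the trisubstituted epoxide occurs at the less substituted C5 with inversion and in the trans-diaxial sense (Fürst–Plattner rule) on the chair fixed by the trans-fused acetal ring, so isopropenyl ends anti to O10 and therefore cis to the carbon that becomes the vinyl group.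

Step 18
Reactants: 26 C1,C10-diol
Product: 27 tertiary α-hydroxy aldehyde (C1HO on C10)
Conditions: SO3·pyridine, DMSO, i-Pr2NEt, CH2Cl2, 0 °C
Reagents that add atoms: none
Why: Parikh–Doering oxidation converts only the primary alcohol of the 1,2-diol; the tertiary hydroxyl is inert and the quaternary C10 cannot epimerise.

Step 19
Reactants: 27 α-hydroxy aldehyde
Product: 28 cyclohexanol with vinyl and OH on C10 and isopropenyl on C5 cis to vinyl
Conditions: Ph3PCH3Br, KN(SiMe3)2, THF, −78 to 0 °C
Reagents that add atoms: methyltriphenylphosphonium bromide, C[P+](c1ccccc1)(c1ccccc1)c1ccccc1.[Br-]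
Why: Wittig methylenation of the aldehyde at low temperature, expected to be faster than α-ketol rearrangement, completes the 1,5-diene with vinyl cis to isopropenyl.

Step 20
Reactants: 28 cis-1-vinyl-2-isopropenylcyclohexan-1-ol
Product: 31 ten-membered enol triflate (OTf on C10; C1=C10 ring-cis; C4=C5 E), via potassium alkoxide 29 (not isolated), via potassium enolate 30 (not isolated)
Conditions: KH (3 equiv), 18-crown-6 (3 equiv), THF, 0 °C to rt; then PhNTf2, −78 to 0 °C
Reagents that add atoms: N-phenylbis(trifluoromethanesulfonimide), O=S(=O)(N(c1ccccc1)S(=O)(=O)C(F)(F)F)C(F)(F)F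
Why: KH with 18-crown-6 gives the dissociated potassium alkoxide 29, whose charge-accelerated [3,3] sigmatropic shift (anionic oxy-Cope rearrangement; closest known type: ring expansion of 1,2-dialkenylcyclohexanols to cyclodec-5-enone enolates that are trapped by an electrophile) forms C2–C3 while C5–C10 breaks and gives enolate 30, which N-phenyltriflimide sulfonylates on oxygen. The ten-membered ring is thus closed by the C2–C3 bond within a chair-like six-centre array, as a six-to-ten ring expansion and not as an end-to-end cyclisation. No stereocentre is created (C5 and C10 become sp2); what must be controlled is the alkene pair, ring-cis C1=C10 and E C4=C5, which requires the chair array with C9 pseudoaxial on C10 and C6 pseudoequatorial on C5. This array is the only one readily open to 28: vinyl and isopropenyl are cis (steps 16 and 17) and the trans-fused acetal ring keeps O6 and C11 equatorial, which fixes the cyclohexane chair with axial isopropenyl and equatorial vinyl, whereas the other chair would need O6 and C11 diaxial and a boat would need the C5–C10 bond eclipsed. The mechanism places the enolate oxygen on C10 and the double bond towards C1, so the triflate, and later C14, can only sit on C10; full deprotonation before warming and trapping at −78 °C should prevent proton exchange towards C9.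

Step 21
Reactants: 31 enol triflate
Product: 32 C14 enal (CHO on C10)
Conditions: Pd(OAc)2 (5 mol%), di(1-adamantyl)-n-butylphosphine (15 mol%), CO/H2 (1:1, 5 bar), Et3N, toluene, 70 °C
Reagents that add atoms: carbon monoxide, [C-]#[O+]
Why: Palladium-catalysed reductive carbonylation (formylation) of the enol triflate: oxidative addition to zerovalent palladium, CO insertion and hydrogenolysis of the acyl complex should give the enal with retention of the C1=C10 geometry.

Step 22
Reactants: 32 C14 enal
Product: 33 lactol (C12 hemiacetal)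
Conditions: AcOH/THF/H2O (3:1:1), 35 °C
Reagents that add atoms: water, O
Why: Acid-catalysed hydrolysis of the allylic furanoside-type acetal is facile, while the enal-conjugated C1=C10 bond is too electron-poor to enter transannular cyclisation.

Step 23
Reactants: 33 lactol
Product: 34 α-methylene 6,12-lactone (O9 TBS; O8 PMB)
Conditions: Dess–Martin periodinane, pyridine, CH2Cl2, 0 °C to rt
Reagents that add atoms: none
Why: Dess–Martin oxidation of the lactol gives the α-methylene-γ-butyrolactone without touching the enal or the ethers.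

Step 24
Reactants: 34 lactone
Product: 35 C9 alcohol
Conditions: HF·pyridine, THF/pyridine, 0 °C to rt
Reagents that add atoms: none
Why: HF·pyridine desilylation frees the C9 hydroxyl under weakly acidic conditions tolerated by the enal, the methylene lactone and the PMB ether.

Step 25
Reactants: 36 neryl acetate
Product: 38 (Z)-3-methyl-6-oxohex-2-en-1-yl acetate, via ozonide 37 (not isolated)
Conditions: O3 (1.0 equiv), CH2Cl2, −78 °C; then PPh3, −78 °C to rt
Reagents that add atoms: ozone, [O-][O+]=O
Why: Ozonolysis is selective for the electron-rich terminal trisubstituted alkene because the 2,3-alkene is deactivated by the allylic acetate; reduction of the ozonide gives the aldehyde with the Z alkene of nerol retained.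

Step 26
Reactants: 39 methyl 2-[bis(2,2,2-trifluoroethoxy)phosphoryl]acetate; 40 3-bromo-1,1-dimethoxypropane
Product: 41 methyl 2-[bis(2,2,2-trifluoroethoxy)phosphoryl]-5,5-dimethoxypentanoate
Conditions: NaH, DMF, 0 °C; then 40, sodium iodide (NaI, cat.), 60 °C
Reagents that add atoms: none
Why: C-alkylation of the sodium salt of the phosphonoacetate with the primary bromide gives the α-substituted Still–Gennari reagent.

Step 27
Reactants: 41 phosphonate; 38 (Z)-3-methyl-6-oxohex-2-en-1-yl acetate
Product: 42 methyl (2Z,6Z)-8-acetoxy-2-(3,3-dimethoxypropyl)-6-methylocta-2,6-dienoate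
Conditions: KN(SiMe3)2, 18-crown-6, THF, −78 °C; then 38
Reagents that add atoms: none
Why: Still–Gennari olefination: the electron-poor bis(trifluoroethyl) phosphonate under dissociating conditions gives kinetic Z-selectivity, placing the ester cis to the C8′ chain.

Step 28
Reactants: 42 dienoate
Product: 43 (2Z,6Z)-2-(3,3-dimethoxypropyl)-6-methylocta-2,6-diene-1,8-diol
Conditions: i-Bu2AlH (5 equiv), CH2Cl2, −78 to 0 °C
Reagents that add atoms: none
Why: i-Bu2AlH reduction converts the conjugated ester into the allylic alcohol and cleaves the acetate, leaving the dimethyl acetal untouched.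

Step 29
Reactants: 43 diol
Product: 44 (2Z,6Z)-2-(3,3-dimethoxypropyl)-6-methylocta-2,6-diene-1,8-diyl diacetate
Conditions: Ac2O, pyridine, 4-(dimethylamino)pyridine (cat.), CH2Cl2, rt
Reagents that add atoms: acetic anhydride, CC(=O)OC(C)=O
Why: Acetylation of both primary allylic alcohols installs the two acetates of the target, which also serve as protecting groups.

Step 30
Reactants: 44 diacetate acetal
Product: 45 (2Z,6Z)-6-methyl-2-(3-oxopropyl)octa-2,6-diene-1,8-diyl diacetate
Conditions: pyridinium p-toluenesulfonate, acetone/H2O (4:1), 45 °C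
Reagents that add atoms: water, O
Why: Mild acid-catalysed hydrolysis of the dimethyl acetal frees the aldehyde without ionising the allylic acetates.

Step 31
Reactants: 46 3-bromobut-3-en-1-ol; 47 isopropylmagnesium chloride
Product: 48 4-methyl-3-methylidenepentan-1-ol
Conditions: 47 (2.5 equiv), PdCl2(dppf) (3 mol%), THF, 0 °C to rt; NH4Cl aq.
Reagents that add atoms: none
Why: Kumada coupling: PdCl2(dppf) couples secondary alkyl Grignard reagents with alkenyl bromides without isomerisation, and the alcohol is carried as its magnesium alkoxide.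

Step 32
Reactants: 48 4-methyl-3-methylidenepentan-1-ol
Product: 49 5-iodo-2-methyl-3-methylidenepentane
Conditions: I2, PPh3, imidazole, CH2Cl2, 0 °C
Reagents that add atoms: iodine, II
Why: Appel-type iodination converts the primary alcohol into the iodide without touching the alkene.

Step 33
Reactants: 39 methyl 2-[bis(2,2,2-trifluoroethoxy)phosphoryl]acetate; 49 5-iodo-2-methyl-3-methylidenepentane
Product: 50 methyl 2-[bis(2,2,2-trifluoroethoxy)phosphoryl]-6-methyl-5-methylideneheptanoate
Conditions: NaH, DMF, 0 °C; then 49, rt to 50 °C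
Reagents that add atoms: none
Why: C-alkylation of the phosphonoacetate anion with the primary homoallylic iodide gives the second Still–Gennari reagent.

Step 34
Reactants: 50 phosphonate; 45 aldehyde
Product: 51 methyl (2Z,6Z,10Z)-12-acetoxy-6-(acetoxymethyl)-10-methyl-2-(4-methyl-3-methylidenepentyl)dodeca-2,6,10-trienoate
Conditions: KN(SiMe3)2, 18-crown-6, THF, −78 °C; then 45
Reagents that add atoms: none
Why: A second Still–Gennari olefination sets the 2Z alkene (ester cis to C4′); the acetates are inert to the preformed phosphonate anion at −78 °C.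

Step 35
Reactants: 51 triene ester
Product: 52 (2Z,6Z,10Z)-12-hydroxy-6-(hydroxymethyl)-10-methyl-2-(4-methyl-3-methylidenepentyl)dodeca-2,6,10-trienoic acid
Conditions: LiOH, THF/MeOH/H2O, rt to 40 °C; then 1 M HCl to pH 3
Reagents that add atoms: lithium hydroxide, [Li+].[OH-]
Why: Saponification frees the hindered carboxylic acid; the two acetates are cleaved at the same time and are restored in step 36.

Step 36
Reactants: 52 dihydroxy acid
Product: 53 (2Z,6Z,10Z)-12-acetoxy-6-(acetoxymethyl)-10-methyl-2-(4-methyl-3-methylidenepentyl)dodeca-2,6,10-trienoic acid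
Conditions: Ac2O, pyridine, 4-(dimethylamino)pyridine (cat.), CH2Cl2, rt; NaHCO3 aq./THF work-up
Reagents that add atoms: acetic anhydride, CC(=O)OC(C)=O
Why: Acetylation of both primary alcohols; any mixed anhydride at the carboxyl group is hydrolysed during the bicarbonate work-up.

Step 37
Reactants: 35 C9 alcohol; 53 diacetoxy trienoic acid
Product: 55 C9 trienoate ester (O8 still PMB), via mixed anhydride 54 (not isolated)
Conditions: 53, 2,4,6-trichlorobenzoyl chloride, Et3N, toluene, rt; then 35, 4-(dimethylamino)pyridine, toluene, rt to 40 °C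
Reagents that add atoms: none
Why: Yamaguchi esterification: 4-(dimethylamino)pyridine attacks the less hindered trienoyl carbonyl of the mixed anhydride and the acylpyridinium acylates the hindered C9 hydroxyl near room temperature, where the 2Z enoate should not isomerise.

Step 38
Reactants: 55 C9 ester
Product: 56 C8 alcohol
Conditions: DDQ, CH2Cl2/pH 7 buffer, 0 °C
Reagents that add atoms: none
Why: Oxidative cleavage of the PMB ether by DDQ (benzylic hydride abstraction, then hydrolysis) frees O8 in the presence of esters, the enal and isolated alkenes.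

Step 39
Reactants: 57 ethyl 2-(hydroxymethyl)prop-2-enoate
Product: 58 ethyl 2-{[(tert-butyldimethylsilyl)oxy]methyl}prop-2-enoate
Conditions: t-BuMe2SiCl, imidazole, CH2Cl2, 0 °C to rt
Reagents that add atoms: tert-butyl(chloro)dimethylsilane, CC(C)(C)[Si](C)(C)Cl
Why: Silylation masks the primary hydroxyl so that the acid can be activated without self-condensation.

Step 40
Reactants: 58 silyl ether ester
Product: 59 2-{[(tert-butyldimethylsilyl)oxy]methyl}prop-2-enoic acid
Conditions: LiOH, THF/H2O, 0 °C to rt; then dilute HCl to pH 4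
Reagents that add atoms: lithium hydroxide, [Li+].[OH-]
Why: Saponification of the ethyl ester; the silyl ether survives aqueous LiOH.

Step 41
Reactants: 56 C8 alcohol; 59 silyl-protected acrylic acid
Product: 60 O-TBS ether of the target
Conditions: N,N′-dicyclohexylcarbodiimide, 4-(dimethylamino)pyridine (cat.), CH2Cl2, 0 °C to rt
Reagents that add atoms: none
Why: Steglich esterification (carbodiimide activation with nucleophilic catalysis) acylates the C8 hydroxyl under near-neutral conditions.

Step 42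
Reactants: 60 O-TBS ether of the target
Product: 61 CNP0240680.3
Conditions: HF·pyridine, THF, 0 °C to rt
Reagents that add atoms: none
Why: HF·pyridine desilylation cleaves the primary allylic silyl ether; the acetates, the acrylate, the methylene lactone and the enal are stable to these weakly acidic conditions.

**Compound list**
1 | (S)-5-(hydroxymethyl)furan-2(5H)-one | O=C1C=C[C@@H](CO)O1 | starting material
2 | (S)-5-[(tert-butyldiphenylsilyloxy)methyl]furan-2(5H)-one | O=C1C=C[C@@H](CO[Si](c2ccccc2)(c2ccccc2)C(C)(C)C)O1 | intermediate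
3 | 2-bromo-3,3-diethoxyprop-1-ene | CCOC(OCC)C(Br)=C | starting material
4 | (3,3-diethoxyprop-1-en-2-yl)lithium (not isolated) | [Li]C(=C)C(OCC)OCC | intermediate
5 | lithium bis(3,3-diethoxyprop-1-en-2-yl)cuprate (not isolated) | [Li+].CCOC(OCC)C(=C)[Cu-]C(=C)C(OCC)OCC | intermediate
6 | (4R,5S)-5-[(tert-butyldiphenylsilyloxy)methyl]-4-(3,3-diethoxyprop-1-en-2-yl)dihydrofuran-2(3H)-one | O=C1C[C@H](C(=C)C(OCC)OCC)[C@@H](CO[Si](c2ccccc2)(c2ccccc2)C(C)(C)C)O1 | intermediate
7 | (3S,4S,5S)-5-[(tert-butyldiphenylsilyloxy)methyl]-4-(3,3-diethoxyprop-1-en-2-yl)-3-hydroxydihydrofuran-2(3H)-one | O=C1[C@@H](O)[C@H](C(=C)C(OCC)OCC)[C@@H](CO[Si](c2ccccc2)(c2ccccc2)C(C)(C)C)O1 | intermediate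
8 | O6-MOP ether of 7 (3-[(2-methoxypropan-2-yl)oxy] lactone, configuration as 7) | O=C1[C@@H](OC(C)(C)OC)[C@H](C(=C)C(OCC)OCC)[C@@H](CO[Si](c2ccccc2)(c2ccccc2)C(C)(C)C)O1 | intermediate
9 | lactol of 8 (tetrahydrofuran-2-ol, both anomers) | OC1[C@@H](OC(C)(C)OC)[C@H](C(=C)C(OCC)OCC)[C@@H](CO[Si](c2ccccc2)(c2ccccc2)C(C)(C)C)O1 | intermediate
10 | (2S,3R,4R)-1-[(tert-butyldiphenylsilyl)oxy]-3-(3,3-diethoxyprop-1-en-2-yl)-4-[(2-methoxypropan-2-yl)oxy]hex-5-en-2-ol | C=C[C@@H](OC(C)(C)OC)[C@H](C(=C)C(OCC)OCC)[C@H](O)CO[Si](c1ccccc1)(c1ccccc1)C(C)(C)C | intermediate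
11 | C8 PMB ether of 10 | C=C[C@@H](OC(C)(C)OC)[C@H](C(=C)C(OCC)OCC)[C@H](OCc1ccc(OC)cc1)CO[Si](c1ccccc1)(c1ccccc1)C(C)(C)C | intermediate
12 | C6 alcohol from 11, MOP removed (not isolated) | C=C[C@@H](O)[C@H](C(=C)C(OCC)OCC)[C@H](OCc1ccc(OC)cc1)CO[Si](c1ccccc1)(c1ccccc1)C(C)(C)C | intermediate
13 | 2-ethoxy-3-methylenetetrahydrofuran (ring O6–C12–C11–C7–C6; vinyl on C6 trans to the C8(OPMB)–C9H2OTBDPS chain on C7; C12 epimers) | C=C[C@H]1OC(OCC)C(=C)[C@@H]1[C@H](OCc1ccc(OC)cc1)CO[Si](c1ccccc1)(c1ccccc1)C(C)(C)C | intermediate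
14 | primary C9 alcohol from 13 | C=C[C@H]1OC(OCC)C(=C)[C@@H]1[C@H](OCc1ccc(OC)cc1)CO | intermediate
15 | C9 aldehyde from 14 | C=C[C@H]1OC(OCC)C(=C)[C@@H]1[C@H](OCc1ccc(OC)cc1)C=O | intermediate
16 | 2-bromoprop-2-en-1-ol | OCC(Br)=C | starting material
17 | [(2-bromoprop-2-en-1-yl)oxy](tert-butyl)dimethylsilane | C=C(Br)CO[Si](C)(C)C(C)(C)C | intermediate
18 | {3-[(tert-butyldimethylsilyl)oxy]prop-1-en-2-yl}lithium (not isolated) | [Li]C(=C)CO[Si](C)(C)C(C)(C)C | intermediate
19 | {3-[(tert-butyldimethylsilyl)oxy]prop-1-en-2-yl}magnesium bromide (not isolated) | Br[Mg]C(=C)CO[Si](C)(C)C(C)(C)C | intermediate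
20 | C9 allylic alcohol (8,9-syn; C10(=CH2)CH2OTBS attached to C9) | C=C[C@H]1OC(OCC)C(=C)[C@@H]1[C@H](OCc1ccc(OC)cc1)[C@@H](O)C(=C)CO[Si](C)(C)C(C)(C)C | intermediate
21 | C9 TBS ether of 20 | C=C[C@H]1OC(OCC)C(=C)[C@@H]1[C@H](OCc1ccc(OC)cc1)[C@@H](O[Si](C)(C)C(C)(C)C)C(=C)CO[Si](C)(C)C(C)(C)C | intermediate
22 | cyclohexene (C5=C10; C10–CH2OTBS; C9–OTBS; C8–OPMB; 2-ethoxy-3-methylenetetrahydrofuran trans-fused at C6/C7) | CCOC1O[C@@H]2C=C(CO[Si](C)(C)C(C)(C)C)[C@H](O[Si](C)(C)C(C)(C)C)[C@@H](OCc3ccc(OC)cc3)[C@H]2C1=C | intermediate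
23 | C1 allylic alcohol from 22 | CCOC1O[C@@H]2C=C(CO)[C@H](O[Si](C)(C)C(C)(C)C)[C@@H](OCc3ccc(OC)cc3)[C@H]2C1=C | intermediate
24 | 5,10-epoxy alcohol (epoxide oxygen trans to O6 and O9) | CCOC1O[C@@H]2[C@H]3O[C@@]3(CO)[C@H](O[Si](C)(C)C(C)(C)C)[C@@H](OCc3ccc(OC)cc3)[C@H]2C1=C | intermediate
25 | prop-1-en-2-ylmagnesium bromide | CC(=C)[Mg]Br | starting material
26 | C1,C10-diol (C5 isopropenyl cis to C6–O, trans to O10) | CCOC1O[C@@H]2[C@H](C(C)=C)[C@](O)(CO)[C@H](O[Si](C)(C)C(C)(C)C)[C@@H](OCc3ccc(OC)cc3)[C@H]2C1=C | intermediate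
27 | tertiary α-hydroxy aldehyde (C1HO on C10) | CCOC1O[C@@H]2[C@H](C(C)=C)[C@](O)(C=O)[C@H](O[Si](C)(C)C(C)(C)C)[C@@H](OCc3ccc(OC)cc3)[C@H]2C1=C | intermediate
28 | cis-1-vinyl-2-isopropenylcyclohexan-1-ol (OH and vinyl on C10; isopropenyl on C5; C9–OTBS; C8–OPMB; acetal ring at C6/C7) | CCOC1O[C@@H]2[C@H](C(C)=C)[C@](O)(C=C)[C@H](O[Si](C)(C)C(C)(C)C)[C@@H](OCc3ccc(OC)cc3)[C@H]2C1=C | intermediate
29 | potassium alkoxide of 28 (not isolated) | [K+].CCOC1O[C@@H]2[C@H](C(C)=C)[C@]([O-])(C=C)[C@H](O[Si](C)(C)C(C)(C)C)[C@@H](OCc3ccc(OC)cc3)[C@H]2C1=C | intermediate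
30 | potassium enolate of the ring-expanded ketone (C1=C10–O−; 4E; not isolated) | [K+].CCOC1O[C@@H]2/C=C(\C)CC/C=C(/[O-])[C@H](O[Si](C)(C)C(C)(C)C)[C@@H](OCc3ccc(OC)cc3)[C@H]2C1=C | intermediate
31 | ten-membered enol triflate (OTf on C10; C2 and C9 cis on C1=C10; 4E) | CCOC1O[C@@H]2/C=C(\C)CC/C=C(/OS(=O)(=O)C(F)(F)F)[C@H](O[Si](C)(C)C(C)(C)C)[C@@H](OCc3ccc(OC)cc3)[C@H]2C1=C | intermediate
32 | C14 enal | CCOC1O[C@@H]2/C=C(\C)CC/C=C(/C=O)[C@H](O[Si](C)(C)C(C)(C)C)[C@@H](OCc3ccc(OC)cc3)[C@H]2C1=C | intermediate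
33 | lactol (C12 hemiacetal, both anomers) | OC1O[C@@H]2/C=C(\C)CC/C=C(/C=O)[C@H](O[Si](C)(C)C(C)(C)C)[C@@H](OCc3ccc(OC)cc3)[C@H]2C1=C | intermediate
34 | α-methylene 6,12-lactone (O9 TBS, O8 PMB) | O=C1O[C@@H]2/C=C(\C)CC/C=C(/C=O)[C@H](O[Si](C)(C)C(C)(C)C)[C@@H](OCc3ccc(OC)cc3)[C@H]2C1=C | intermediate
35 | C9 alcohol (O8 PMB) | O=C1O[C@@H]2/C=C(\C)CC/C=C(/C=O)[C@H](O)[C@@H](OCc3ccc(OC)cc3)[C@H]2C1=C | intermediate
36 | neryl acetate, (Z)-3,7-dimethylocta-2,6-dien-1-yl acetate | CC(=O)OC/C=C(/C)CCC=C(C)C | starting material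
37 | (Z)-5-(5,5-dimethyl-1,2,4-trioxolan-3-yl)-3-methylpent-2-en-1-yl acetate (ozonide, not isolated) | CC(=O)OC/C=C(/C)CCC1OOC(C)(C)O1 | intermediate
38 | (Z)-3-methyl-6-oxohex-2-en-1-yl acetate | CC(=O)OC/C=C(/C)CCC=O | intermediate
39 | methyl 2-[bis(2,2,2-trifluoroethoxy)phosphoryl]acetate | COC(=O)CP(=O)(OCC(F)(F)F)OCC(F)(F)F | starting material
40 | 3-bromo-1,1-dimethoxypropane | COC(CCBr)OC | starting material
41 | methyl 2-[bis(2,2,2-trifluoroethoxy)phosphoryl]-5,5-dimethoxypentanoate | COC(=O)C(CCC(OC)OC)P(=O)(OCC(F)(F)F)OCC(F)(F)F | intermediate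
42 | methyl (2Z,6Z)-8-acetoxy-2-(3,3-dimethoxypropyl)-6-methylocta-2,6-dienoate | COC(=O)/C(CCC(OC)OC)=C\CC/C(C)=C\COC(C)=O | intermediate
43 | (2Z,6Z)-2-(3,3-dimethoxypropyl)-6-methylocta-2,6-diene-1,8-diol | OC/C(CCC(OC)OC)=C\CC/C(C)=C\CO | intermediate
44 | (2Z,6Z)-2-(3,3-dimethoxypropyl)-6-methylocta-2,6-diene-1,8-diyl diacetate | CC(=O)OC/C(CCC(OC)OC)=C\CC/C(C)=C\COC(C)=O | intermediate
45 | (2Z,6Z)-6-methyl-2-(3-oxopropyl)octa-2,6-diene-1,8-diyl diacetate | CC(=O)OC/C(CCC=O)=C\CC/C(C)=C\COC(C)=O | intermediate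
46 | 3-bromobut-3-en-1-ol | OCCC(Br)=C | starting material
47 | isopropylmagnesium chloride | CC(C)[Mg]Cl | starting material
48 | 4-methyl-3-methylidenepentan-1-ol | OCCC(=C)C(C)C | intermediate
49 | 5-iodo-2-methyl-3-methylidenepentane | ICCC(=C)C(C)C | intermediate
50 | methyl 2-[bis(2,2,2-trifluoroethoxy)phosphoryl]-6-methyl-5-methylideneheptanoate | COC(=O)C(CCC(=C)C(C)C)P(=O)(OCC(F)(F)F)OCC(F)(F)F | intermediate
51 | methyl (2Z,6Z,10Z)-12-acetoxy-6-(acetoxymethyl)-10-methyl-2-(4-methyl-3-methylidenepentyl)dodeca-2,6,10-trienoate | COC(=O)/C(=C\CC/C(=C/CC/C(C)=C\COC(C)=O)COC(C)=O)CCC(=C)C(C)C | intermediate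
52 | (2Z,6Z,10Z)-12-hydroxy-6-(hydroxymethyl)-10-methyl-2-(4-methyl-3-methylidenepentyl)dodeca-2,6,10-trienoic acid | OC(=O)/C(=C\CC/C(=C/CC/C(C)=C\CO)CO)CCC(=C)C(C)C | intermediate
53 | (2Z,6Z,10Z)-12-acetoxy-6-(acetoxymethyl)-10-methyl-2-(4-methyl-3-methylidenepentyl)dodeca-2,6,10-trienoic acid | OC(=O)/C(=C\CC/C(=C/CC/C(C)=C\COC(C)=O)COC(C)=O)CCC(=C)C(C)C | intermediate
54 | mixed anhydride of 53 and 2,4,6-trichlorobenzoic acid (not isolated) | O=C(OC(=O)/C(=C\CC/C(=C/CC/C(C)=C\COC(C)=O)COC(C)=O)CCC(=C)C(C)C)c1c(Cl)cc(Cl)cc1Cl | intermediate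
55 | C9 trienoate ester of 35 (O8 PMB) | O=C1O[C@@H]2/C=C(\C)CC/C=C(/C=O)[C@H](OC(=O)/C(=C\CC/C(=C/CC/C(C)=C\COC(C)=O)COC(C)=O)CCC(=C)C(C)C)[C@@H](OCc3ccc(OC)cc3)[C@H]2C1=C | intermediate
56 | C8 alcohol (C9 trienoate) | O=C1O[C@@H]2/C=C(\C)CC/C=C(/C=O)[C@H](OC(=O)/C(=C\CC/C(=C/CC/C(C)=C\COC(C)=O)COC(C)=O)CCC(=C)C(C)C)[C@@H](O)[C@H]2C1=C | intermediate
57 | ethyl 2-(hydroxymethyl)prop-2-enoate | CCOC(=O)C(=C)CO | starting material
58 | ethyl 2-{[(tert-butyldimethylsilyl)oxy]methyl}prop-2-enoate | CCOC(=O)C(=C)CO[Si](C)(C)C(C)(C)C | intermediate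
59 | 2-{[(tert-butyldimethylsilyl)oxy]methyl}prop-2-enoic acid | OC(=O)C(=C)CO[Si](C)(C)C(C)(C)C | intermediate
60 | O-TBS ether of the target (silyl on the acrylate CH2OH) | O=C1O[C@@H]2/C=C(\C)CC/C=C(/C=O)[C@H](OC(=O)/C(=C\CC/C(=C/CC/C(C)=C\COC(C)=O)COC(C)=O)CCC(=C)C(C)C)[C@@H](OC(=O)C(=C)CO[Si](C)(C)C(C)(C)C)[C@H]2C1=C | intermediate
61 | CNP0240680.3 (6R,7S,8S,9S in germacrane numbering) | C=C(CO)C(=O)O[C@H]1[C@H]2C(=C)C(=O)O[C@@H]2/C=C(\C)CC/C=C(/C=O)[C@@H]1OC(=O)/C(=C\CC/C(=C/CC/C(C)=C\COC(C)=O)COC(C)=O)CCC(=C)C(C)C | target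

Total step count: 42
Longest linear sequence: 27 steps (1 to 61 through steps 1–10, 12–24, 37, 38, 41, 42)

**Steps most likely to fail**

Step 20. O-sulfonylation of the hindered enolate by N-phenyltriflimide may be slower than proton exchange between the enolate and alkoxide that has not yet rearranged, so the enolate may lose its regiochemistry or be quenched to the ketone. Fallback, setting out from 28: the same KH/18-crown-6 rearrangement is run and the enolate is quenched at −78 °C with Me3SiCl/Et3N, which silylates oxygen within seconds, to give the trimethylsilyl enol ether F1. After isolation, MeLi (THF, 0 °C) cleaves the O–Si bond to the lithium enolate F2 with double-bond position and geometry unchanged. N-(5-chloropyridin-2-yl)bis(trifluoromethanesulfonimide) at −78 °C then gives 31, where the route is rejoined.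

Step 17. Backside attack at C5 has to pass the axial silyloxy group on C9; if it is slow, the magnesium alkoxide can shift the epoxide to C1–C10 (Payne rearrangement) and the Grignard reagent then adds at C1.

Step 21. The alkenylpalladium or acylpalladium intermediate may be hydrogenolysed before CO insertion is complete, giving simple reduction of the triflate, or the enal may be reduced further under H2. Fallback, setting out from 31: alkoxycarbonylation (Pd(OAc)2, PPh3, CO 1 atm, MeOH, Et3N, DMF, 60 °C) gives the methyl ester F3. i-Bu2AlH (CH2Cl2, −78 °C) reduces it to the allylic alcohol F4, and MnO2 (CH2Cl2) oxidises this to 32, where the route is rejoined.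

**Further compounds**
F1 | step 20 | trimethylsilyl enol ether of the ring-expanded ketone (OSiMe3 on C10, otherwise as 31) | CCOC1O[C@@H]2/C=C(\C)CC/C=C(/O[Si](C)(C)C)[C@H](O[Si](C)(C)C(C)(C)C)[C@@H](OCc3ccc(OC)cc3)[C@H]2C1=C
F2 | step 20 | lithium enolate corresponding to 30 | [Li+].CCOC1O[C@@H]2/C=C(\C)CC/C=C(/[O-])[C@H](O[Si](C)(C)C(C)(C)C)[C@@H](OCc3ccc(OC)cc3)[C@H]2C1=C
F3 | step 21 | methyl ester (C14 as CO2Me on C10, otherwise as 32) | CCOC1O[C@@H]2/C=C(\C)CC/C=C(/C(=O)OC)[C@H](O[Si](C)(C)C(C)(C)C)[C@@H](OCc3ccc(OC)cc3)[C@H]2C1=C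
F4 | step 21 | allylic alcohol (C14 as CH2OH on C10) | CCOC1O[C@@H]2/C=C(\C)CC/C=C(/CO)[C@H](O[Si](C)(C)C(C)(C)C)[C@@H](OCc3ccc(OC)cc3)[C@H]2C1=C
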